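## Retrosynthetic overview

Locants are those of the azulene skeleton: ring A (five-membered) = C1, C2, C3, C3a, C8a; ring B (seven-membered) = C3a, C4–C8, C8a.

1. The aryl ester at C4 is made last by acylation; ring B is opened at C6=C7 (ring-closing metathesis), so ring A is built first and ring B second.
2. C4–O and C5 are traced back to a vinyl group on C3a (hydroxyl-directed epoxidation, then opening with an isopropenyl copper reagent).
3. Key disconnection: C8a–C1 and C3a–C3 of ring A, both formed in one flask by double allylboration of a masked 1,3-keto-aldehyde (C1–C2–C3) with an enantioenriched, diene-derived 1,2-bis(boronate).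
4. Enabling feature: in ring A the carbinol carbons C1 and C3 each flank one of the two adjacent fusion carbons (C8a, C3a), and C3a also carries C4. Ring A is therefore the adduct of a 1,3-dicarbonyl unit and a vicinal bis-allyl donor, whose transposed alkene becomes C4=C5 and serves as the handle for ring B.
5. Absolute configuration enters once (catalytic enantioselective diboration) and is relayed through two chair transition states; the trans ring fusion is already fixed on the monocyclic stage.

Key step: step 8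

Assumption: the antipode of the TADDOL-derived phosphonite ligand in step 7 is the one that delivers the (2R)-bis(boronate); the sense of induction is assigned by analogy with terminal alkenes and cis-dienes.

Assumption: 4-[(tert-butyldimethylsilyl)oxy]benzoic acid and (2E)-1-chlorobut-2-ene are purchased; a minor Z content in the latter is harmless because that alkene terminus is excised in step 12.

## Route

Step 1
Reactants: 1 ethyl 4-methyl-3-oxopentanoate
Product: 2 ethyl [2-(propan-2-yl)-1,3-dioxolan-2-yl]acetate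
Conditions: HOCH2CH2OH, TsOH·H2O (cat.), toluene, reflux, azeotropic removal of water
Reagents that add atoms: ethane-1,2-diol OCCO
Why: Acid-catalysed ketalisation of the ketone of a β-keto ester masks the ketone, so that the aldehyde made next is not an enolised 1,3-dicarbonyl compound.

Step 2
Reactants: 2 ethyl [2-(propan-2-yl)-1,3-dioxolan-2-yl]acetate
Product: 3 [2-(propan-2-yl)-1,3-dioxolan-2-yl]acetaldehyde
Conditions: iBu2AlH (1.05 equiv), CH2Cl2, −78 °C; aq potassium sodium tartrate
Reagents that add atoms: none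
Why: Partial reduction of an ester to the aldehyde at low temperature, which stops at the stable aluminium hemiacetal until work-up.

Step 3
Reactants: 4 but-2-yn-1-ol
Product: 6 (2Z)-3-iodobut-2-en-1-ol, via cyclic sodium alkenylalanate 5 (not isolated)
Conditions: NaAlH2(OCH2CH2OCH3)2, THF, 0 °C → rt; then I2, −78 → 0 °C
Reagents that add atoms: iodine [I][I]
Why: Hydroxyl-directed trans-hydroalumination of a propargylic alcohol puts aluminium on C3 inside a five-membered alanate, and iodinolysis with retention should give the (Z)-iodide with iodine cis to CH2OH.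

Step 4
Reactants: 6 (2Z)-3-iodobut-2-en-1-ol
Product: 7 (2Z)-3-iodobut-2-enal
Conditions: MnO2 (excess), CH2Cl2, rt, dark
Reagents that add atoms: none
Why: Allylic alcohol oxidation on MnO2 is neutral and mild and should keep the alkene geometry.

Step 5
Reactants: 7 (2Z)-3-iodobut-2-enal
Product: 8 (3Z)-4-iodopenta-1,3-diene
Conditions: Ph3PCH3Br, KN(SiMe3)2, THF, −78 → 0 °C
Reagents that add atoms: methyltriphenylphosphonium bromide [Br-].C[P+](c1ccccc1)(c1ccccc1)c1ccccc1
Why: Wittig methylenation of the enal; fast 1,2-addition of the unstabilised ylide at low temperature should leave the β-iodo alkene and its geometry untouched.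

Step 6
Reactants: 8 (3Z)-4-iodopenta-1,3-diene
Product: 11 (3Z,6E)-4-methylocta-1,3,6-triene, via dienyllithium 9 (not isolated), via dienylzinc chloride 10 (not isolated)
Conditions: tBuLi (2.1 equiv), Et2O, −78 °C; ZnCl2, THF, −78 → 0 °C; (E)-CH3CH=CHCH2Cl, Pd(PPh3)4 (3 mol %), 0 °C → rt
Reagents that add atoms: (2E)-1-chlorobut-2-ene C/C=C/CCl
Why: Iodine–lithium exchange and transmetalation to zinc proceed with retention of alkene geometry, and the Negishi coupling of an alkenylzinc with an allylic chloride joins the less substituted allyl terminus, which should give the skipped triene with the butenyl group cis to the vinyl group.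

Step 7
Reactants: 11 (3Z,6E)-4-methylocta-1,3,6-triene
Product: 12 2,2'-[(2R,3Z,6E)-4-methylocta-3,6-diene-1,2-diyl]bis(4,4,5,5-tetramethyl-1,3,2-dioxaborolane)
Conditions: B2pin2 (1.05 equiv), Pt(dba)3 (3 mol %), TADDOL-derived phenylphosphonite ligand (6 mol %), THF, 60 °C; used directly
Reagents that add atoms: bis(pinacolato)diboron CC1(C)OB(OC1(C)C)B1OC(C)(C)C(C)(C)O1
Why: Platinum-catalysed enantioselective 1,2-diboration of the terminal alkene of a diene that cannot reach the s-cis conformation (cis substituent on C4), with the chiral phosphonite setting the boron-bearing stereocentre; the trisubstituted and 1,2-disubstituted alkenes should stay untouched because this catalyst engages only terminal alkenes.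

Step 8
Reactants: 12 2,2'-[(2R,3Z,6E)-4-methylocta-3,6-diene-1,2-diyl]bis(4,4,5,5-tetramethyl-1,3,2-dioxaborolane); 3 [2-(propan-2-yl)-1,3-dioxolan-2-yl]acetaldehyde
Product: 16 (1R,3R,4R,5R)-4-[(2E)-but-2-en-1-yl]-5-ethenyl-4-methyl-1-(propan-2-yl)cyclopentane-1,3-diol, via first allylboration adduct 13 (not isolated), via hydroxy ketone allylboronate 14 (not isolated), via cyclised O-boronate 15 (not isolated)
Conditions: toluene, 60 °C; then in the same flask TsOH·H2O (20 mol %), THF/H2O, 40 °C; aq NaHCO3
Reagents that add atoms: water O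
Why: The secondary allylic boronate of 12 adds to aldehyde 3 through a closed chair transition state (aldehyde substituent equatorial, the cis butenyl CH2 axial, the CH2B group pseudo-equatorial), which forms the C8a–C1 bond, sets the quaternary centre and the C1 carbinol with methyl cis to oxygen, and transposes the alkene to an (E)-allylic primary boronate. Acid then removes the dioxolane, and the liberated isopropyl ketone is attacked by the γ-carbon of this second allylboronate, which forms the C3a–C3 bond and closes ring A (a 5-exo-trig closure onto the carbonyl carbon, through a boron chair fused to the forming cyclopentane). The closest known reaction type is the tandem double allylboration of keto-aldehydes with diene-derived 1,2-bis(boronates), which gives cyclohexane-1,4-diols from 1,4-dicarbonyl compounds; here a 1,3-dicarbonyl unit should give the cyclopentane-1,3-diol. C8a and C1 are controlled by the boron-bearing stereocentre and the (Z)-geometry of 12. C3a and C3 are controlled by the (E)-allylboronate chair with isopropyl equatorial, which places the new hydroxyl cis to the vinyl group, and by the C1 hydroxyl, which should sit cis to the incoming ketone oxygen (hydrogen bond, no 1,3-clash with isopropyl). The step needs aldehyde-before-ketone chemoselectivity, secured by keeping the ketone as its ketal until the first bond exists, and γ-regioselectivity, which is inherent to allylboronates.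

Step 9
Reactants: 16 (1R,3R,4R,5R)-4-[(2E)-but-2-en-1-yl]-5-ethenyl-4-methyl-1-(propan-2-yl)cyclopentane-1,3-diol
Product: 17 (1R,2R,3R,4R)-3-[(2E)-but-2-en-1-yl]-2-ethenyl-3-methyl-1-(propan-2-yl)-4-[(triethylsilyl)oxy]cyclopentan-1-ol
Conditions: Et3SiOTf (1.1 equiv), 2,6-lutidine, CH2Cl2, −78 °C
Reagents that add atoms: triethylsilyl trifluoromethanesulfonate CC[Si](CC)(CC)OS(=O)(=O)C(F)(F)F
Why: Silylation should discriminate the secondary from the far more hindered tertiary hydroxyl, which leaves the tertiary alcohol as the only directing group.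

Step 10
Reactants: 17 (1R,2R,3R,4R)-3-[(2E)-but-2-en-1-yl]-2-ethenyl-3-methyl-1-(propan-2-yl)-4-[(triethylsilyl)oxy]cyclopentan-1-ol
Product: 18 (1R,2S,3R,4R)-3-[(2E)-but-2-en-1-yl]-3-methyl-2-[(2R)-oxiran-2-yl]-1-(propan-2-yl)-4-[(triethylsilyl)oxy]cyclopentan-1-ol
Conditions: VO(acac)2 (10 mol %), tBuOOH (anhydrous), toluene, 25–40 °C
Reagents that add atoms: tert-butyl hydroperoxide CC(C)(C)OO
Why: Hydroxyl-directed epoxidation of a homoallylic alcohol, in which the vanadate ester of the tertiary alcohol delivers oxygen to the vinyl group through a chair-like transition state (isopropyl and the ring carbon equatorial, the allylic hydrogen eclipsing the alkene) that should give the (2R)-oxirane, while the butenyl alkene has no free hydroxyl within reach.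

Step 11
Reactants: 18 (1R,2S,3R,4R)-3-[(2E)-but-2-en-1-yl]-3-methyl-2-[(2R)-oxiran-2-yl]-1-(propan-2-yl)-4-[(triethylsilyl)oxy]cyclopentan-1-ol
Product: 19 (1R,2S,3R,4R)-3-[(2E)-but-2-en-1-yl]-2-[(1S)-1-hydroxy-3-methylbut-3-en-1-yl]-3-methyl-1-(propan-2-yl)-4-[(triethylsilyl)oxy]cyclopentan-1-ol
Conditions: CH2=C(CH3)MgBr (3 equiv), CuI (15 mol %), THF, −30 → 0 °C; aq NH4Cl
Reagents that add atoms: isopropenylmagnesium bromide CC(=C)[Mg]Br
Why: Copper-catalysed opening of a terminal epoxide by an alkenyl Grignard reagent at the unsubstituted carbon, which leaves the new carbinol stereocentre untouched.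

Step 12
Reactants: 19 (1R,2S,3R,4R)-3-[(2E)-but-2-en-1-yl]-2-[(1S)-1-hydroxy-3-methylbut-3-en-1-yl]-3-methyl-1-(propan-2-yl)-4-[(triethylsilyl)oxy]cyclopentan-1-ol
Product: 20 (1R,3R,3aS,4S,8aR)-6,8a-dimethyl-3-(propan-2-yl)-1-[(triethylsilyl)oxy]-1,2,3,3a,4,5,8,8a-octahydroazulene-3,4-diol
Conditions: second-generation Grubbs catalyst (5 mol %), CH2Cl2 (5 mM), 40 °C
Reagents that add atoms: none
Why: Ring-closing metathesis between the butenyl group and the 1,1-disubstituted alkene should form the trisubstituted cycloheptene of ring B, and because the two arms are trans on the cyclopentane the trans ring fusion follows.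

Step 13
Reactants: 20 (1R,3R,3aS,4S,8aR)-6,8a-dimethyl-3-(propan-2-yl)-1-[(triethylsilyl)oxy]-1,2,3,3a,4,5,8,8a-octahydroazulene-3,4-diol; 21 4-[(tert-butyldimethylsilyl)oxy]benzoic acid
Product: 22 (1R,3R,3aS,4S,8aR)-3-hydroxy-6,8a-dimethyl-3-(propan-2-yl)-1-[(triethylsilyl)oxy]-1,2,3,3a,4,5,8,8a-octahydroazulen-4-yl 4-[(tert-butyldimethylsilyl)oxy]benzoate
Conditions: DCC, DMAP, CH2Cl2, 0 °C → rt
Reagents that add atoms: none
Why: Steglich esterification should acylate the only secondary hydroxyl, since the tertiary alcohol does not react under these conditions.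

Step 14
Reactants: 22 (1R,3R,3aS,4S,8aR)-3-hydroxy-6,8a-dimethyl-3-(propan-2-yl)-1-[(triethylsilyl)oxy]-1,2,3,3a,4,5,8,8a-octahydroazulen-4-yl 4-[(tert-butyldimethylsilyl)oxy]benzoate
Product: 23 (1R,3R,3aS,4S,8aR)-1,3-dihydroxy-6,8a-dimethyl-3-(propan-2-yl)-1,2,3,3a,4,5,8,8a-octahydroazulen-4-yl 4-hydroxybenzoate
Conditions: HF·pyridine, THF/pyridine, 0 °C → rt
Reagents that add atoms: none
Why: Fluoride-mediated cleavage of both silyl ethers (aryl and secondary alkyl) under buffered conditions that should leave the aryl ester, the tertiary alcohol and the trisubstituted alkene intact.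

## Compound list

1 | ethyl 4-methyl-3-oxopentanoate | CCOC(=O)CC(=O)C(C)C | starting material
2 | ethyl [2-(propan-2-yl)-1,3-dioxolan-2-yl]acetate | CCOC(=O)CC1(C(C)C)OCCO1 | intermediate
3 | [2-(propan-2-yl)-1,3-dioxolan-2-yl]acetaldehyde | O=CCC1(C(C)C)OCCO1 | intermediate
4 | but-2-yn-1-ol | CC#CCO | starting material
5 | sodium 2,2-bis(2-methoxyethoxy)-3-methyl-2,5-dihydro-1,2-oxaluminol-2-uide (cyclic alkenylalanate, Al bonded to O and to C3) | CC1=CCO[Al-]1(OCCOC)OCCOC.[Na+] | intermediate (not isolated)
6 | (2Z)-3-iodobut-2-en-1-ol | OC/C=C(/C)I | intermediate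
7 | (2Z)-3-iodobut-2-enal | O=C/C=C(/C)I | intermediate
8 | (3Z)-4-iodopenta-1,3-diene | C=C/C=C(/C)I | intermediate
9 | (penta-2,4-dien-2-yl)lithium, lithium cis to the vinyl group (geometry of 8 retained) | C=C/C=C(/C)[Li] | intermediate (not isolated)
10 | chloro(penta-2,4-dien-2-yl)zinc, zinc cis to the vinyl group | C=C/C=C(/C)[Zn]Cl | intermediate (not isolated)
11 | (3Z,6E)-4-methylocta-1,3,6-triene | C=C/C=C(/C)C/C=C/C | intermediate
12 | 2,2'-[(2R,3Z,6E)-4-methylocta-3,6-diene-1,2-diyl]bis(4,4,5,5-tetramethyl-1,3,2-dioxaborolane) | C/C=C/C/C(C)=C\[C@H](B1OC(C)(C)C(C)(C)O1)CB1OC(C)(C)C(C)(C)O1 | intermediate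
13 | pinacol [(2E,4R,6E)-4-methyl-4-{(1R)-1-[(4,4,5,5-tetramethyl-1,3,2-dioxaborolan-2-yl)oxy]-2-[2-(propan-2-yl)-1,3-dioxolan-2-yl]ethyl}octa-2,6-dien-1-yl]boronate | C/C=C/C[C@](C)(/C=C/CB1OC(C)(C)C(C)(C)O1)[C@H](OB1OC(C)(C)C(C)(C)O1)CC1(C(C)C)OCCO1 | intermediate (not isolated)
14 | pinacol {(2E,4R,6E)-4-[(1R)-1-hydroxy-4-methyl-3-oxopentyl]-4-methylocta-2,6-dien-1-yl}boronate | C/C=C/C[C@](C)(/C=C/CB1OC(C)(C)C(C)(C)O1)[C@H](O)CC(=O)C(C)C | intermediate (not isolated)
15 | diol 16 with its tertiary hydroxyl as the pinacol borate ester (O–Bpin) | C/C=C/C[C@@]1(C)[C@H](O)C[C@@](OB2OC(C)(C)C(C)(C)O2)(C(C)C)[C@@H]1C=C | intermediate (not isolated)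
16 | (1R,3R,4R,5R)-4-[(2E)-but-2-en-1-yl]-5-ethenyl-4-methyl-1-(propan-2-yl)cyclopentane-1,3-diol (both hydroxyls, the methyl and the vinyl group on one face) | C/C=C/C[C@@]1(C)[C@H](O)C[C@@](O)(C(C)C)[C@@H]1C=C | intermediate
17 | (1R,2R,3R,4R)-3-[(2E)-but-2-en-1-yl]-2-ethenyl-3-methyl-1-(propan-2-yl)-4-[(triethylsilyl)oxy]cyclopentan-1-ol | C/C=C/C[C@@]1(C)[C@H](O[Si](CC)(CC)CC)C[C@@](O)(C(C)C)[C@@H]1C=C | intermediate
18 | (1R,2S,3R,4R)-3-[(2E)-but-2-en-1-yl]-3-methyl-2-[(2R)-oxiran-2-yl]-1-(propan-2-yl)-4-[(triethylsilyl)oxy]cyclopentan-1-ol | C/C=C/C[C@@]1(C)[C@H](O[Si](CC)(CC)CC)C[C@@](O)(C(C)C)[C@@H]1[C@@H]2CO2 | intermediate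
19 | (1R,2S,3R,4R)-3-[(2E)-but-2-en-1-yl]-2-[(1S)-1-hydroxy-3-methylbut-3-en-1-yl]-3-methyl-1-(propan-2-yl)-4-[(triethylsilyl)oxy]cyclopentan-1-ol | C/C=C/C[C@@]1(C)[C@H](O[Si](CC)(CC)CC)C[C@@](O)(C(C)C)[C@@H]1[C@@H](O)CC(C)=C | intermediate
20 | (1R,3R,3aS,4S,8aR)-6,8a-dimethyl-3-(propan-2-yl)-1-[(triethylsilyl)oxy]-1,2,3,3a,4,5,8,8a-octahydroazulene-3,4-diol | CC1=CC[C@@]2(C)[C@H](O[Si](CC)(CC)CC)C[C@@](O)(C(C)C)[C@@H]2[C@@H](O)C1 | intermediate
21 | 4-[(tert-butyldimethylsilyl)oxy]benzoic acid | CC(C)(C)[Si](C)(C)Oc1ccc(cc1)C(=O)O | starting material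
22 | (1R,3R,3aS,4S,8aR)-3-hydroxy-6,8a-dimethyl-3-(propan-2-yl)-1-[(triethylsilyl)oxy]-1,2,3,3a,4,5,8,8a-octahydroazulen-4-yl 4-[(tert-butyldimethylsilyl)oxy]benzoate | CC1=CC[C@@]2(C)[C@H](O[Si](CC)(CC)CC)C[C@@](O)(C(C)C)[C@@H]2[C@@H](OC(=O)c2ccc(O[Si](C)(C)C(C)(C)C)cc2)C1 | intermediate
23 | (1R,3R,3aS,4S,8aR)-1,3-dihydroxy-6,8a-dimethyl-3-(propan-2-yl)-1,2,3,3a,4,5,8,8a-octahydroazulen-4-yl 4-hydroxybenzoate | CC1=CC[C@@]2(C)[C@H](O)C[C@@](O)(C(C)C)[C@@H]2[C@@H](OC(=O)c2ccc(O)cc2)C1 | target

## Step count and risks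

Total steps: 14 (steps 1–2 aldehyde branch, steps 3–7 boron branch, steps 8–14 after convergence). Longest linear sequence: 12 steps (steps 3 to 14, from but-2-yn-1-ol).

**Step 8 (key step).** The ring-closing allylboration may be slow at the hindered isopropyl ketone, so that protodeboronation of the allylic boronate competes during the acidic unmasking. The facial selectivity of ring closure (cis-1,3-diol versus the epimeric pair at C3/C3a) also rests on a modest conformational bias. The fallback sets out from 12 and 3 and comes back at 16. The first stage is run as before (toluene, 60 °C, giving 13), but the flask is then worked up oxidatively (NaOH, H2O2) to give (2E,4R,6E)-4-{(1R)-1-hydroxy-2-[2-(propan-2-yl)-1,3-dioxolan-2-yl]ethyl}-4-methylocta-2,6-dien-1-ol F1. The primary allylic hydroxyl is exchanged selectively for bromide (CBr4, PPh3, CH2Cl2, −20 °C) to give (2E,4R,6E)-1-bromo-4-{(1R)-1-hydroxy-2-[2-(propan-2-yl)-1,3-dioxolan-2-yl]ethyl}-4-methylocta-2,6-diene F2. Aqueous HCl/THF then frees the ketone to give (5R,6R,8E)-6-[(1E)-3-bromoprop-1-en-1-yl]-5-hydroxy-2,6-dimethyldec-8-en-3-one F3, and indium powder added to the same flask closes the ring by an intramolecular Barbier allylation (γ-attack), in which indium chelated between the free hydroxyl and the ketone oxygen should enforce the cis-diol, arriving at 16.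

**Step 10.** Oxygen transfer from the hindered tertiary vanadate to a monosubstituted alkene may be slow. That would allow background oxidation of the butenyl alkene and erode facial selectivity at the new carbinol carbon. The fallback sets out from 17 and comes back at 18. The tertiary alcohol is converted (nBuLi, then Boc2O, THF, −78 → 0 °C) into tert-butyl (1R,2R,3R,4R)-3-[(2E)-but-2-en-1-yl]-2-ethenyl-3-methyl-1-(propan-2-yl)-4-[(triethylsilyl)oxy]cyclopentyl carbonate F4. Iodocarbonate cyclisation onto the vinyl group (I2, MeCN, −20 °C) should give, through a chair with the iodomethyl group equatorial, the six-membered cyclic iodocarbonate F5 (carbonate ring fused across the former carbinol carbon and the adjacent ring CH). K2CO3 in MeOH then cleaves the carbonate and closes the epoxide, arriving at 18.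

**Step 7.** Boron may add across the diene in the 1,4-sense, or with insufficient enantiofacial discrimination on this 4,4-disubstituted diene, and every later stereocentre depends on this one. The cis substituent on the diene is the safeguard against 1,4-addition; the fallback replaces catalyst-controlled enantioselection by a resolution. It sets out from 11 and comes back at 13, the first intermediate of step 8. Diboration with an achiral catalyst (Pt(dba)3, PCy3, B2pin2, THF, 60 °C) gives the racemic bis(boronate) F6. The first allylboration with 3 is then run as a kinetic resolution (chiral BINOL-derived phosphoric acid, 5 mol %, toluene, −30 °C, two equivalents of F6), which should consume mainly the (2R) enantiomer and leave the (2S) enantiomer F7. The adduct is 13, and the acid stage of step 8 leads on to 16.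

## Further compounds

F1 | step 8 | (2E,4R,6E)-4-{(1R)-1-hydroxy-2-[2-(propan-2-yl)-1,3-dioxolan-2-yl]ethyl}-4-methylocta-2,6-dien-1-ol | C/C=C/C[C@](C)(/C=C/CO)[C@H](O)CC1(C(C)C)OCCO1
F2 | step 8 | (2E,4R,6E)-1-bromo-4-{(1R)-1-hydroxy-2-[2-(propan-2-yl)-1,3-dioxolan-2-yl]ethyl}-4-methylocta-2,6-diene | C/C=C/C[C@](C)(/C=C/CBr)[C@H](O)CC1(C(C)C)OCCO1
F3 | step 8 | (5R,6R,8E)-6-[(1E)-3-bromoprop-1-en-1-yl]-5-hydroxy-2,6-dimethyldec-8-en-3-one | C/C=C/C[C@](C)(/C=C/CBr)[C@H](O)CC(=O)C(C)C
F4 | step 10 | tert-butyl (1R,2R,3R,4R)-3-[(2E)-but-2-en-1-yl]-2-ethenyl-3-methyl-1-(propan-2-yl)-4-[(triethylsilyl)oxy]cyclopentyl carbonate | C/C=C/C[C@@]1(C)[C@H](O[Si](CC)(CC)CC)C[C@@](OC(=O)OC(C)(C)C)(C(C)C)[C@@H]1C=C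
F5 | step 10 | cyclic iodocarbonate of 17 (4-(iodomethyl)-1,3-dioxan-2-one fused to the cyclopentane across the former carbinol carbon and the adjacent ring CH) | C/C=C/C[C@@]1(C)[C@H](O[Si](CC)(CC)CC)C[C@]2(C(C)C)OC(=O)O[C@@H](CI)[C@H]12
F6 | step 7 | racemic 2,2'-[(3Z,6E)-4-methylocta-3,6-diene-1,2-diyl]bis(4,4,5,5-tetramethyl-1,3,2-dioxaborolane) | C/C=C/C/C(C)=C\C(B1OC(C)(C)C(C)(C)O1)CB1OC(C)(C)C(C)(C)O1
F7 | step 7 | 2,2'-[(2S,3Z,6E)-4-methylocta-3,6-diene-1,2-diyl]bis(4,4,5,5-tetramethyl-1,3,2-dioxaborolane) | C/C=C/C/C(C)=C\[C@@H](B1OC(C)(C)C(C)(C)O1)CB1OC(C)(C)C(C)(C)O1
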